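The data are calculated on assumed constants, noise included.

Late in the flask, the excess follows from the ratio of two leftovers, so the thing to watch and count is half-lives of the left-handed substrate.

- gamma: left-handed substrate 0.10 M; right-handed substrate 0.10 M; reagent 0.15 M; free catalyst 72 µM; run made earlier
- flask: left-handed substrate 0.10 M; reagent 0.300 M; free catalyst 72 µM; right-handed substrate 0.10 M; time 8.0 d

gamma run (percent of the left-handed substrate and right-handed substrate together charged)

| time / d | right-handed substrate / % | left-handed substrate / % |
|---|---|---|
| 0.333 | 48.7 | 46.6 |
| 0.625 | 48.8 | 41.0 |
| 1.04 | 50.6 | 36.5 |
| 1.25 | 47.6 | 34.4 |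
| 1.67 | 47.1 | 31.6 |
| 2.08 | 48.4 | 27.4 |
| 2.50 | 46.3 | 24.7 |

(standard deviation of a reading: 1 percentage point)

- free catalyst is single-handed; left-handed substrate and right-handed substrate are mirror images of each other, charged as a racemate, each of them at the stated concentration
- what was read earlier has a scatter of 1 percentage point, one standard deviation
- what may be going on: left-handed product <-> right-handed product; free catalyst <-> dormant form; reagent + catalyst intermediate A -> free catalyst + left-handed product; reagent + catalyst intermediate B -> free catalyst + right-handed product; free catalyst + left-handed substrate <-> catalyst intermediate A; 2 free catalyst -> spent catalyst; free catalyst + right-handed substrate <-> catalyst intermediate B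

1. whether the excess of right-handed substrate over left-handed substrate among what is left of the two reaches 80% by 8.0 d (no / yes)
2. the highest excess of right-handed substrate over left-handed substrate among what is left of the two up to 8.0 d

The ladder is read from the last gamma reading, with its scatter. Starting from half of the charge, the left-handed substrate in gamma falls on average at 0.282 d⁻¹, a half-life of 2.46 d. The right-handed substrate in gamma falls on average at 0.0308 d⁻¹, a half-life of 22.5 d. Their ratio, the selectivity factor, reads 9.17. The time allowed, 8.0 d, is longer than the first half-life and shorter than the second, so at these paces the left-handed substrate goes first while the right-handed substrate passes 0.109 of a half-life for each left-handed one.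

An excess of 80% means left-handed substrate at 0.111 of the right-handed, and each left-handed half-life divides that ratio by 1.85. The half-lives asked for are therefore 3.56.

At the gamma pace, the flask holds 3.26 half-lives, fewer than that. But the flask carries twice the reagent, which stands in both steps that make product. If the pace follows the reagent, the count is 6.51, more than asked, and the excess ends near 96.5%. This reckoning commits to that figure.

The forecast differs on the top: it says yes with 85%, within 75% to 97%, noting that “scatter cannot exclude first order”.

The flask gives yes, with a top of 99.2% at 8.00 d, higher than the forecast's range reaches.

    left-handed product ⇌ right-handed product (k = 0.00901 h⁻¹)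
    free catalyst ⇌ dormant form (K = 3.10, k = 0.348 h⁻¹)
    reagent + catalyst intermediate A → free catalyst + left-handed product (k = 164 M⁻¹ h⁻¹)
    reagent + catalyst intermediate B → free catalyst + right-handed product (k = 78.2 M⁻¹ h⁻¹)
    free catalyst + left-handed substrate ⇌ catalyst intermediate A (K = 110 M⁻¹, k = 18400 M⁻¹ h⁻¹)
    2 free catalyst → spent catalyst (k = 445 M⁻¹ h⁻¹)
    free catalyst + right-handed substrate ⇌ catalyst intermediate B (K = 13.0 M⁻¹, k = 2100 M⁻¹ h⁻¹)

The flask passed 80% at 3.31 d, with 43.2% of the two charged still standing as right-handed substrate. Set against the 3.56 half-lives asked for, that time makes one left-handed half-life in the flask 0.931 d on average, shorter than half the gamma reading. The 8.0 d of the flask then holds 8.59 such half-lives, and at that time the left-handed substrate stood at 0.142%.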